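**Retrosynthetic overview**
1. Sargachromanol C (15) ⇒ global desilylation of 14 ⇒ C6'–C7' bond by B-alkyl Suzuki coupling of diene 7 (via 9-BBN) with (E)-vinyl iodide 13.
2. 13 ⇒ Zr-catalysed carboalumination/iodination of alkyne 12 ⇒ silyloxy ester 11 ⇒ methyl (R)-glycidate (8) + isobutenyl Grignard (9); C9' is bought.
3. 7 ⇒ Wittig methylenation of enal 6 ⇒ SeO2 oxidation of the (E)-methyl of the prenyl terminus of 5.
4. Chromanol 4 ⇒ anodic para-C–H cycloetherification of phenol 3, in which the tertiary OH becomes the ring oxygen (key step).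
5. 3 ⇒ 9-BBN/Suzuki union of (R)-linalool (1) with 3-bromo-5-methylphenol (2); C2 is bought. Only one ring is formed (the dihydropyran of the chroman); the benzene ring is purchased.

Assumption: commercial (R)-(−)-linalool and methyl (R)-glycidate are taken as ≥98% ee; a telescoped one-pot sequence is counted as one step.

**Route**

Step 1
Reactants: 1 (R)-(−)-linalool; 2 3-bromo-5-methylphenol
Product: 3 3-[(3R)-3-hydroxy-3,7-dimethyloct-6-en-1-yl]-5-methylphenol
Conditions: 1, 9-BBN (2.2 equiv), THF, 0 °C → rt; then 2, Pd(dppf)Cl2 (3 mol%), 3 M aq. K3PO4 (4 equiv), DMF, 60 °C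
Reagents that add atoms: none (9-BBN delivers only H)
Why: 9-BBN hydroborates only the monosubstituted vinyl group, anti-Markovnikov, and the alkylborane undergoes B-alkyl Suzuki–Miyaura coupling; the stereocenter comes from linalool and no bond to it is touched.

Step 2
Reactants: 3
Product: 4 (2R)-2,8-dimethyl-2-(4-methylpent-3-en-1-yl)-3,4-dihydro-2H-chromen-6-ol
Conditions: undivided cell, graphite(+)/Pt(−), 5 mA cm⁻², 4.2 F mol⁻¹, LiClO4 (0.1 M), 2,6-lutidine (2 equiv), MeOH, 0 °C; concentrate; CSA (5 mol%), 4 Å MS, CH2Cl2, 0 °C; then ascorbic acid (3 equiv), THF/H2O, rt (one pot, nothing isolated)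
Reagents that add atoms: none (MeOH appears only in the transient 8a-methoxy ketal and is expelled again)
Why: Proposed new method: anodic dehydrogenative para-C–H cycloetherification of a phenol by a meta-tethered tertiary alcohol through a quinone-monoketal relay. Two successive 2e⁻ oxidations take the phenol via phenoxonium ions (para attack by MeOH or the tertiary OH, then ipso attack) to the fused 8a-methoxy dienone ketal, and any acyclic 4,4-dimethoxy dienone is funnelled to it by the CSA transketalisation. Ascorbate then reduces this ketal with loss of MeOH to the aromatic chroman-6-ol. Over-oxidising on purpose to the stable monoketal avoids the problem that the chromanol is easier to oxidise than the starting phenol. The phenol should oxidise several hundred mV below the trisubstituted alkene, and C2 is retained because its C–O bond is never broken. Closest known reactions: anodic or PhI(OAc)2 oxidation of phenols and p-methoxyphenols in MeOH to p-quinone monoketals, and ascorbic-acid reduction of 8a-alkoxytocopherones to tocopherols.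

Step 3
Reactants: 4
Product: 5 (2R)-2,8-dimethyl-2-(4-methylpent-3-en-1-yl)-6-(triisopropylsilyloxy)chroman
Conditions: TIPSCl, imidazole, DMF, rt
Reagents that add atoms: triisopropylsilyl chloride, CC(C)[Si](Cl)(C(C)C)C(C)C
Why: Standard silylation of the unhindered phenol; TIPS is chosen so the aryl silyl ether survives Se(IV)/peroxide, the ylide and aqueous phosphate, yet falls to fluoride.

Step 4
Reactants: 5
Product: 6 (2E)-5-[(2R)-2,8-dimethyl-6-(triisopropylsilyloxy)chroman-2-yl]-2-methylpent-2-enal
Conditions: SeO2 (0.5 equiv), t-BuOOH (3 equiv), salicylic acid (10 mol%), CH2Cl2, rt; filter; MnO2, CH2Cl2, rt (telescoped)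
Reagents that add atoms: selenium dioxide, O=[Se]=O (oxygen donor, turned over by tert-butyl hydroperoxide, CC(C)(C)OO)
Why: Sharpless SeO2/TBHP allylic oxidation (ene reaction then [2,3]-shift) selects the (E)-methyl at the disubstituted end of the trisubstituted alkene; MnO2 converts the alcohol/aldehyde mixture to the (E)-enal.

Step 5
Reactants: 6
Product: 7 (2R)-2,8-dimethyl-2-[(3E)-4-methylhexa-3,5-dien-1-yl]-6-(triisopropylsilyloxy)chroman
Conditions: Ph3PCH3Br, KHMDS, THF, 0 °C → rt
Reagents that add atoms: methyltriphenylphosphonium bromide, C[P+](c1ccccc1)(c1ccccc1)c1ccccc1.[Br-]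
Why: Wittig methylenation of the enal; the new C=C has no geometry and the existing (E)-alkene is untouched.

Step 6
Reactants: 8 methyl (R)-glycidate; 9 2-methylprop-1-en-1-ylmagnesium bromide
Product: 10 methyl (2R)-2-hydroxy-5-methylhex-4-enoate
Conditions: 9 (1.3 equiv), CuBr·SMe2 (10 mol%), THF, −78 → −40 °C
Reagents that add atoms: none beyond reactants 8 and 9
Why: Copper-catalysed SN2 epoxide opening at the unsubstituted C3 of the glycidate (the ester survives at low temperature); the purchased C2 stereocenter is not involved and stays (R).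

Step 7
Reactants: 10
Product: 11 methyl (2R)-2-[(tert-butyldimethylsilyl)oxy]-5-methylhex-4-enoate
Conditions: TBSCl, imidazole, DMF, rt
Reagents that add atoms: tert-butyldimethylsilyl chloride, CC(C)(C)[Si](C)(C)Cl
Why: Routine silyl protection of the secondary alcohol, needed for the aldehyde-level intermediate and the organoaluminium step.

Step 8
Reactants: 11
Product: 12 (3R)-3-[(tert-butyldimethylsilyl)oxy]-6-methylhept-5-en-1-yne
Conditions: DIBAL-H (1.1 equiv), CH2Cl2, −78 °C; then MeOH, dimethyl (1-diazo-2-oxopropyl)phosphonate, K2CO3, −78 °C → rt (one pot)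
Reagents that add atoms: dimethyl (1-diazo-2-oxopropyl)phosphonate, COP(=O)(OC)C(=[N+]=[N-])C(C)=O (supplies the terminal alkyne carbon)
Why: Partial ester reduction to the aldehyde (held as the aluminium hemiacetal) followed by Seyferth–Gilbert homologation with the Ohira–Bestmann reagent; the α-silyloxy stereocenter is carried through unchanged.

Step 9
Reactants: 12
Product: 13 (1E,3R)-3-[(tert-butyldimethylsilyl)oxy]-1-iodo-2,6-dimethylhepta-1,5-diene
Conditions: AlMe3 (3 equiv), Cp2ZrCl2 (0.3 equiv), H2O (1 equiv), CH2Cl2, −20 °C; then I2, THF, −30 → 0 °C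
Reagents that add atoms: trimethylaluminium, C[Al](C)C; iodine, II
Why: Negishi Zr-catalysed syn-carboalumination places Me on the internal and Al on the terminal alkyne carbon, and iodinolysis with retention gives only the (E)-vinyl iodide; the trisubstituted alkene is inert.

Step 10
Reactants: 7; 13
Product: 14 (2R)-2-[(3E,7E,9R)-9-[(tert-butyldimethylsilyl)oxy]-4,8,12-trimethyltrideca-3,7,11-trien-1-yl]-2,8-dimethyl-6-(triisopropylsilyloxy)chroman
Conditions: 7, 9-BBN (1.3 equiv), THF, 0 °C → rt; then 13, Pd(dppf)Cl2 (5 mol%), AsPh3 (10 mol%), 3 M aq. K3PO4, DMF, rt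
Reagents that add atoms: none
Why: 9-BBN adds only to the terminal vinyl of the diene (anti-Markovnikov) to give the homoallylic borane, and B-alkyl Suzuki–Miyaura coupling forms C6'–C7' with retention of the vinyl iodide geometry, so C7'=C8' is (E).

Step 11
Reactants: 14
Product: 15 sargachromanol C, (2R)-2-[(3E,7E,9R)-9-hydroxy-4,8,12-trimethyltrideca-3,7,11-trien-1-yl]-2,8-dimethyl-3,4-dihydro-2H-chromen-6-ol
Conditions: TBAF (4 equiv), AcOH (4 equiv), THF, 0 °C → rt, under Ar
Reagents that add atoms: none
Why: Fluoride cleaves both the aryl TIPS and the secondary TBS ether (silyl ether deprotection); buffering protects the oxidation-prone chromanol and no stereocenter or alkene is affected.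

**Compound list**
1 | (R)-(−)-linalool | CC(C)=CCC[C@@](C)(O)C=C | starting material
2 | 3-bromo-5-methylphenol | Cc1cc(O)cc(Br)c1 | starting material
3 | 3-[(3R)-3-hydroxy-3,7-dimethyloct-6-en-1-yl]-5-methylphenol | CC(C)=CCC[C@@](C)(O)CCc1cc(C)cc(O)c1 | intermediate
4 | (2R)-2,8-dimethyl-2-(4-methylpent-3-en-1-yl)chroman-6-ol | CC(C)=CCC[C@]1(C)CCc2cc(O)cc(C)c2O1 | intermediate
5 | TIPS ether of 4 | CC(C)=CCC[C@]1(C)CCc2cc(O[Si](C(C)C)(C(C)C)C(C)C)cc(C)c2O1 | intermediate
6 | (2E)-5-[(2R)-2,8-dimethyl-6-(TIPSO)chroman-2-yl]-2-methylpent-2-enal | O=C/C(C)=C/CC[C@]1(C)CCc2cc(O[Si](C(C)C)(C(C)C)C(C)C)cc(C)c2O1 | intermediate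
7 | (2R)-2,8-dimethyl-2-[(3E)-4-methylhexa-3,5-dien-1-yl]-6-(TIPSO)chroman | C=C/C(C)=C/CC[C@]1(C)CCc2cc(O[Si](C(C)C)(C(C)C)C(C)C)cc(C)c2O1 | intermediate
8 | methyl (R)-glycidate (methyl (2R)-oxirane-2-carboxylate) | COC(=O)[C@H]1CO1 | starting material
9 | 2-methylprop-1-en-1-ylmagnesium bromide | CC(C)=C[Mg]Br | starting material
10 | methyl (2R)-2-hydroxy-5-methylhex-4-enoate | COC(=O)[C@H](O)CC=C(C)C | intermediate
11 | methyl (2R)-2-(TBSO)-5-methylhex-4-enoate | COC(=O)[C@H](O[Si](C)(C)C(C)(C)C)CC=C(C)C | intermediate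
12 | (3R)-3-(TBSO)-6-methylhept-5-en-1-yne | C#C[C@H](O[Si](C)(C)C(C)(C)C)CC=C(C)C | intermediate
13 | (1E,3R)-3-(TBSO)-1-iodo-2,6-dimethylhepta-1,5-diene | I/C=C(\C)[C@H](O[Si](C)(C)C(C)(C)C)CC=C(C)C | intermediate
14 | 9'-O-TBS, 6-O-TIPS sargachromanol C | CC(C)=CC[C@@H](O[Si](C)(C)C(C)(C)C)/C(C)=C/CC/C(C)=C/CC[C@]1(C)CCc2cc(O[Si](C(C)C)(C(C)C)C(C)C)cc(C)c2O1 | intermediate
15 | sargachromanol C | CC(C)=CC[C@@H](O)/C(C)=C/CC/C(C)=C/CC[C@]1(C)CCc2cc(O)cc(C)c2O1 | target

**Totals**
Total steps: 11. Longest linear sequence: 7 (steps 1, 2, 3, 4, 5, 10, 11 from linalool; the glycidate branch is 6).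

**Three steps most likely to fail**
1. Step 2 (proposed new electrochemical cycloetherification). Risks are phenoxyl radical coupling, ortho attack, and incomplete funnelling to the cyclic ketal. Fallback with known chemistry: use 1-bromo-2,5-dimethoxy-3-methylbenzene in step 1 instead of 2, oxidise with CAN to the hydroxyalkyl benzoquinone, form the cyclic 8a-methoxy ketal with HC(OMe)3/MeOH/H⁺, and reduce to 4. This is the established quinone-ketal chroman synthesis, which keeps the tertiary C–O bond (retention).
2. Step 4 (SeO2 allylic oxidation). Risks are modest yield and over- or mis-oxidation. Fallback: ozonolysis of the prenyl alkene of 5 to the chain aldehyde (O3, then Me2S), followed by an E-selective Wittig reaction with the stabilised ylide Ph3P=C(CH3)CHO to reach 6.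
3. Step 8 (one-pot DIBAL/Ohira–Bestmann). Risks are over-reduction and base-induced erosion of the α-silyloxy stereocenter. Fallback: isolate the aldehyde at −78 °C and use Corey–Fuchs homologation (CBr4/PPh3, then n-BuLi at −78 °C), which avoids exposing the α-silyloxy aldehyde to basic methanol.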